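You are asked what stands in the flask at 8.0 h, so look for the one concentration that sets the order of the rate.

- concentration of first product at 8.0 h, in M
- concentration of starting material at 8.0 h, in M
- concentration of released group at 8.0 h, in M

| setting | dusk | midnight | winter | flask |
|---|---|---|---|---|
| starting material | 0.40 M (fed, over 4.0 h) | 0.40 M (fed, over 4.0 h) | 0.20 M (fed, over 4.0 h) | 0.40 M (fed, over 4.0 h) |
| coupling partner | 0.21 M | 0.48 M | 0.32 M | 0.320 M |
| remark | run made earlier | run made earlier | run made earlier |  |
| time |  |  |  | 8.0 h |

The flask differs from the midnight run in coupling partner alone, 0.320 M against 0.48 M, so midnight is the run to scale from.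

| run | time / h | first product / % | starting material / % |
|---|---|---|---|
| dusk | 0.833 | 0 | 25 |
| dusk | 1.33 | 0 | 33 |
| dusk | 2.00 | 4 | 47 |
| dusk | 4.00 | 2 | 94 |
| dusk | 6.00 | 7 | 92 |
| dusk | 10.0 | 9 | 89 |
| midnight | 1.50 | 1 | 35 |
| midnight | 3.00 | 3 | 69 |
| midnight | 5.00 | 13 | 86 |
| midnight | 6.00 | 14 | 81 |
| midnight | 8.00 | 19 | 79 |
| midnight | 10.0 | 22 | 77 |
| winter | 0.833 | 1 | 21 |
| winter | 1.33 | 0 | 32 |
| winter | 2.50 | 3 | 58 |
| winter | 5.00 | 9 | 89 |
| winter | 10.0 | 20 | 80 |

(each reading ± 1.5 percentage points)

- on the list of suspects stand: coupling partner + double product -> triple product + released group; coupling partner + triple product -> tetra adduct + released group; starting material + coupling partner -> first product + released group; coupling partner -> decomposed reagent; coupling partner + first product -> double product + released group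
- percentages count the whole charge, also what has not yet gone in

Dusk and midnight share one charge of starting material. At 10.0 h the logarithms of their shares left stand in the ratio 2.24, close to the ratio 2.29 of their [coupling partner]. So I read the loss as first order in coupling partner. Winter, with half the charge of starting material, still loses 20.0% at 10.0 h, so I don't let the share lost follow that charge.

From midnight's 79% at 8.00 h I read 0.491 /M: the exposure coefficient, minus the logarithm of the share of starting material left at that time, per unit of [coupling partner] charged. For the flask this leaves 85.5%, so my own figures are [starting material] 0.342 M, and first product and released group each about 0.0582 M.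

The forecast gives 0.05 M, 0.348 M and 0.053 M, on the ground that “the first coupling dominates”.

The flask gives first product 0.0576 M, starting material 0.339 M and released group 0.0648 M, so the forecast holds on starting material and is low on the other two.

    coupling partner + double product → triple product + released group (k = 0.0181 /M/h)
    coupling partner + triple product → tetra adduct + released group (k = 0.120 /M/h)
    starting material + coupling partner → first product + released group (k = 0.136 /M/h)
    coupling partner → decomposed reagent (k = 0.0636 /h)
    coupling partner + first product → double product + released group (k = 0.0910 /M/h)

The flask keeps 84.7% of its starting material, against the 85.5% reckoned from midnight. Raise [coupling partner] to 1.3 M in the neighbouring flask, 4.06 times the charge, and the same coefficient leaves 52.8%. Its coupling partner stands at 45% of its own charge at 8.00 h, against 44% in the flask. That neighbouring flask holds 51.2% starting material, 37.7% first product and 10.7% double product.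

The data were generated by integration for substances that don't exist.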